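## The problem

The target 21 is a 4-hydroxy-5,6-epoxycyclohex-2-en-1-one. Its ring carbons are numbered here C1 (ketone), C2 (bearing the acetoxymethyl carbon C7), C3, C4 (carbinol), C5 and C6 (oxirane carbons). C5 is fully substituted and carries C1' of a side chain that bears a free hydroxyl at C1' and continues as a (2'E,6'E)-triene of farnesyl origin.

Only one carbocycle has to be closed, but it carries four contiguous stereocentres: C4 (S), C5 (R), C6 (R) and C1' (S). C5 and C6 are tied to each other by the oxirane, whose oxygen lies trans to the C4 hydroxyl. C1' sits outside the ring on a freely rotating bond, so it cannot be expected to follow from the ring centres and must be set by a reagent. C4 and C1' flank C5 as two alkenyl carbinols of the same sense, which suggests building C5 as an alkene carbon between two separately made carbinols and creating C5 and C6 together by one epoxidation.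

The finished molecule tolerates little. The γ-hydroxy epoxy enone eliminates or aromatises with base. The C7 acetate is an allylic acetate of Baylis–Hillman type, open to SN2' attack. The C1' allylic alcohol ionises in strong acid. The three trisubstituted alkenes of the chain rule out peracids and electrophilic halogen late in the route. The ketone, the acetate and the free hydroxyls must therefore appear late and under near-neutral conditions.

The feature that opens the route is this: C2 is the α-carbon of an acrylate unit (C7 as carboxyl carbon, C2=C3 as alkene), and its neighbour C1 is an oxidised carbon on the oxirane carbon C6. C1–C2 is therefore the bond a Morita–Baylis–Hillman reaction makes between an enoate α-carbon and an aldehyde, and making it closes the ring C1–C6.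

## Retrosynthesis

**Endgame, 21 back to 17.** No skeletal bond is cut. The sensitive groups of 21 are traced back to a C1 carbinol, an ethyl ester and two triethylsilyl ethers: 21 from enone 20 by desilylation, 20 from alcohol 19 by oxidation, 19 from diol 18 by acetylation of the primary hydroxyl, and 18 from hydroxy ester 17 by reduction. Oxidising C1 before reducing the ester would leave a keto ester that cannot be reduced selectively at C7. The same silyl group is placed on O4 and O1' so that one mildly acidic fluoride treatment ends the synthesis. The forward steps must tell a primary from a secondary hydroxyl and must oxidise C1 without base.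

**C1–C2, 17 back to 16.** Cutting C1–C2 turns the epoxycyclohexene 17 into the open-chain epoxy aldehyde 16, which carries a simple E-enoate. The neighbouring cut at C3–C4 would make a target stereocentre (C4) in the ring closure and would need a stereodefined Z-alkenyl halide. Cutting C4–C5 together with C1–C6 would need a cycloaddition between two electron-rich partners. The C1–C2 cut asks only for an E-alkene, because the regenerated alkene ends up inside the ring, and the one centre it creates (C1) is later erased. The forward reaction must add a nucleophilic catalyst to the enoate without touching the oxirane or the C4 silyloxy group.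

**Oxirane, 16 back to 14.** The aldehyde 16 comes from epoxy alcohol 15 by oxidation, and the two C–O bonds of the oxirane are cut to give the trisubstituted allylic alcohol 14. The C1 hydroxyl is the only free hydroxyl in 14, so a titanium tartrate can bind there and epoxidise C5=C6 alone among five alkenes. A hydroxyl-directed epoxidation from C1' would instead hit the more electron-rich C2'=C3' alkene. The forward reaction must deliver oxygen to the face that gives the C5/C6 configuration of 21; the cis relation of C4 and C1 on the oxirane is already fixed by the alkene geometry.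

**C3–C4, 14 back to 9 and 10.** Alcohol 14 comes from the 4-methoxybenzyl ether 13, 13 from the C4 carbinol 12 by silylation, and 12 from the ynoate 11 by trans-reduction. Cutting C3–C4 of 11 gives enal 9 and ethyl propiolate 10. The shorter cut at C4–C5 (an alkenyl metal adding to ethyl 4-oxobut-2-enoate) would form the C4 carbinol with no reliable control. The C3–C4 cut costs two more steps but places C4 under catalyst control in an alkynylation of an α-substituted enal, a well-established substrate class. The forward reactions must keep the C5=C6 geometry of the enal and reduce the alkyne to the E-alkene only.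

**C4–C5 and the alkene, 9 back to 4.** The formyl carbon of 9 is cut from C5, giving the alkenyllithium 8 and, behind it, the iodide 7 and its free alcohol 6. The iodide comes from propargylic alcohol 4 through the stannane 5. Trans-addition of H and Sn across the alkyne, with tin directed to the carbon next to the free C1' hydroxyl, gives the trisubstituted alkene with the C5 substituent cis to the C1 methylene. The forward reaction must be regioselective between two oxygenated alkyne flanks; only the flank with the free hydroxyl directs.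

**C5–C1', 4 back to 2 and 3.** Cutting the bond between C1' and the alkyne gives farnesal 2 and 4-methoxybenzyl propargyl ether 3, both achiral; 2 comes from farnesol 1 by oxidation. The whole side chain thus comes from a commercial terpene with both alkene geometries in place. The ether 3 brings in C1 already protected by a group that is not silicon-based, which matters at the alkenyllithium stage. The forward reaction must set C1' (S) by catalyst control on a β,β-disubstituted enal.

## Roads not taken

**Alternative 1:** Lactone-tethered dihydroxylation. The C5–O and C1'–O bonds are cut: a fused butenolide A2, in which the lactone carbonyl is the future C2' and the lactone oxygen sits on C6, would be dihydroxylated with catalytic OsO4 and N-methylmorpholine N-oxide to the cis-fused dihydroxy lactone A1.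
- Merits: the syn addition on a bicyclic substrate sets the relative configuration of C5 and C1' in one reliable catalytic step. In this respect it is better than the chosen plan, which sets C1' and C5 in two separate reagent-controlled steps.
- Weak points: the step forms no C–C bond and closes no ring, so the carbocycle must already exist. A1 is also far from 21: eleven carbons of the chain must be grown from a lactone carbonyl, including the trisubstituted E-alkene next to the C1' carbinol; and C1 is a methylene that must be oxidised to the ketone. The ring enoate alkene of A2 is a second electron-poor alkene that competes for OsO4.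
- Comparison: the chosen plan sets against the better C5/C1' control a much shorter path after its key step and the use of farnesal as the intact chain.

**Alternative 2:** Siloxyfuran–dioxolone Diels–Alder with oxa-bridge opening. C4–C5 and C1–C6 are cut: the 2-silyloxyfuran A4 would add across the ring alkene of the chiral dioxolone A5, and opening of the oxygen bridge would give the cyclic carbonate A3.
- Merits: two C–C bonds and the six-membered ring form in one convergent step, and A3 already carries the ketone, the acetate, the C4 hydroxyl and every oxygen of the target. If it worked it would be clearly shorter than the chosen plan, and this has to be conceded.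
- Weak points: both partners are electron-rich, so there is no electronic match. Furan cycloadditions are reversible, and a trisubstituted enol carbonate is a poor dienophile. Facial selectivity on A5 would have to come from the C1' centre across a rotatable bond, and the endo/exo ratio decides the C4/C5 relationship. A3 also holds a cis carbonate where 21 has an oxirane, so an inversion at C6 is needed on a γ-hydroxy enone that aromatises easily.
- Comparison: the chosen plan sets against the brevity a known reaction type for every bond and separate, reagent-controlled steps for C1', C4 and the oxirane.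

**Alternative 3:** Nozaki–Hiyama–Kishi ring closure at C3–C4. The C3–C4 bond is cut: the Z-alkenyl iodide A7, with its aldehyde on the oxirane carbon C5, would be closed by CrCl2 with catalytic NiCl2 to the epoxycyclohexenol A6.
- Merits: alkenylchromium additions tolerate the oxirane and the acetate, and as a ring closure this reaction is probably more dependable than a phosphine-mediated closure of an enoate. The acetate is already in place, so the endgame is shorter. Both points are conceded.
- Weak points: A7 needs a stereodefined trisubstituted Z-alkenyl iodide and a hindered aldehyde on a fully substituted oxirane carbon. The C1 ether centre must be built only to be destroyed. Most seriously, the target centre C4 is created in the ring closure under substrate control alone and cannot be corrected afterwards.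
- Comparison: the chosen plan fixes C4 by a catalyst before the ring is closed, the only centre formed in its ring closure is disposable, and its precursor needs nothing harder than an E-enoate.

Key step: step 12

Assumption 1: the zinc catalyst built from (R,R)-ProPhenol is taken to add alkynes to the Re face of enals; steps 2 and 6 need Re- and Si-face addition, hence the (R,R)- and (S,S)-ligands, and if the sense proves opposite the two ligands are exchanged with no other change.

Assumption 2: the C1 epimer drawn for 17–19 (hydroxyl trans to the oxirane oxygen) stands for either epimer or their mixture, since C1 becomes the ketone in step 15.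

## Route

Step 1
Reactants: 1 (2E,6E)-farnesol
Product: 2 (2E,6E)-farnesal
Conditions: PhI(OAc)2, TEMPO (2,2,6,6-tetramethylpiperidin-1-oxyl, 10 mol %), CH2Cl2, rt
Reagents that add atoms: none
Why: Oxoammonium oxidation of a primary allylic alcohol stops at the enal and neither isomerises the 2E alkene nor touches the other trisubstituted alkenes.

Step 2
Reactants: 2 (2E,6E)-farnesal; 3 4-methoxybenzyl propargyl ether
Product: 4 (4S,5E,9E)-1-[(4-methoxybenzyl)oxy]-6,10,14-trimethylpentadeca-5,9,13-trien-2-yn-4-ol
Conditions: 3 (3 equiv), Me2Zn (3 equiv), (R,R)-ProPhenol [2,6-bis{[(R)-2-(hydroxydiphenylmethyl)pyrrolidin-1-yl]methyl}-4-methylphenol, 20 mol %], Ph3P=O (40 mol %), toluene, 4 °C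
Reagents that add atoms: none
Why: Zinc–ProPhenol asymmetric alkynylation of an α,β-unsaturated aldehyde; the dinuclear zinc complex binds the enal and transfers the alkynyl group to one carbonyl face, setting C1' (S) under catalyst control, and the alkyne brings in C1 already protected.

Step 3
Reactants: 4 (4S,5E,9E)-1-[(4-methoxybenzyl)oxy]-6,10,14-trimethylpentadeca-5,9,13-trien-2-yn-4-ol
Product: 6 (2Z,4S,5E,9E)-3-iodo-1-[(4-methoxybenzyl)oxy]-6,10,14-trimethylpentadeca-2,5,9,13-tetraen-4-ol, via alkenylstannane 5 (not isolated)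
Conditions: Bu3SnH (1.05 equiv), [(C5Me5)RuCl]4 (2.5 mol %), CH2Cl2, rt; then I2, 2,6-lutidine, 0 °C
Reagents that add atoms: iodine, [I][I]
Why: Hydroxyl-directed ruthenium-catalysed trans-hydrostannation: hydrogen bonding of the free C1' hydroxyl to the chloride ligand puts tin on the proximal alkyne carbon C5 and hydrogen on C6 from the opposite side, so tin is cis to the C1 methylene; iododestannylation then proceeds with retention, and the ether flank does not direct.

Step 4
Reactants: 6 (2Z,4S,5E,9E)-3-iodo-1-[(4-methoxybenzyl)oxy]-6,10,14-trimethylpentadeca-2,5,9,13-tetraen-4-ol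
Product: 7 triethyl{[(2Z,4S,5E,9E)-3-iodo-1-[(4-methoxybenzyl)oxy]-6,10,14-trimethylpentadeca-2,5,9,13-tetraen-4-yl]oxy}silane
Conditions: Et3SiCl, imidazole, 4-(dimethylamino)pyridine (cat.), CH2Cl2, 0 °C to rt
Reagents that add atoms: chlorotriethylsilane, CC[Si](Cl)(CC)CC
Why: Standard silylation of a secondary allylic alcohol; the triethylsilyl ether survives the organolithium, zinc, hydride and oxidation steps that follow and is removed at the end under buffered HF.

Step 5
Reactants: 7 triethyl{[(2Z,4S,5E,9E)-3-iodo-1-[(4-methoxybenzyl)oxy]-6,10,14-trimethylpentadeca-2,5,9,13-tetraen-4-yl]oxy}silane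
Product: 9 (2Z)-4-[(4-methoxybenzyl)oxy]-2-[(1S,2E,6E)-3,7,11-trimethyl-1-(triethylsilyloxy)dodeca-2,6,10-trien-1-yl]but-2-enal, via alkenyllithium 8 (not isolated)
Conditions: t-BuLi (2.1 equiv), Et2O, −78 °C; then DMF, −78 to 0 °C; aq. NH4Cl
Reagents that add atoms: N,N-dimethylformamide, CN(C)C=O
Why: Iodine–lithium exchange at −78 °C gives a configurationally stable alkenyllithium that DMF formylates with retention of alkene geometry; the C1 oxygen carries a benzyl-type ether because a silyl ether cis to the lithium would migrate to carbon.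

Step 6
Reactants: 9 (2Z)-4-[(4-methoxybenzyl)oxy]-2-[(1S,2E,6E)-3,7,11-trimethyl-1-(triethylsilyloxy)dodeca-2,6,10-trien-1-yl]but-2-enal; 10 ethyl propiolate
Product: 11 ethyl (4S,5E)-4-hydroxy-7-[(4-methoxybenzyl)oxy]-5-[(1S,2E,6E)-3,7,11-trimethyl-1-(triethylsilyloxy)dodeca-2,6,10-trien-1-yl]hept-5-en-2-ynoate (C7 oxymethylene cis to C4)
Conditions: 10 (3 equiv), Me2Zn (3 equiv), (S,S)-ProPhenol [2,6-bis{[(S)-2-(hydroxydiphenylmethyl)pyrrolidin-1-yl]methyl}-4-methylphenol, 20 mol %], Ph3P=O (40 mol %), toluene, 4 °C
Reagents that add atoms: none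
Why: Zinc–ProPhenol alkynylation with an alkyl propiolate, for which α-substituted enals are established substrates; the ligand antipode to that of step 2 delivers the alkynyl group to the Si face and sets the ring carbon C4 (S) under catalyst control.

Step 7
Reactants: 11 ethyl (4S,5E)-4-hydroxy-7-[(4-methoxybenzyl)oxy]-5-[(1S,2E,6E)-3,7,11-trimethyl-1-(triethylsilyloxy)dodeca-2,6,10-trien-1-yl]hept-5-en-2-ynoate
Product: 12 ethyl (2E,4S,5E)-4-hydroxy-7-[(4-methoxybenzyl)oxy]-5-[(1S,2E,6E)-3,7,11-trimethyl-1-(triethylsilyloxy)dodeca-2,6,10-trien-1-yl]hepta-2,5-dienoate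
Conditions: NaAlH2(OCH2CH2OMe)2, THF, −78 °C; aq. potassium sodium tartrate
Reagents that add atoms: none
Why: Alkoxide-directed trans-hydroalumination of a γ-hydroxy ynoate: the C4 alkoxide delivers hydride to C3 and protonation of the C2 alanate on work-up gives the E-enoate; at −78 °C the ester is not reduced and no stereocentre is touched.

Step 8
Reactants: 12 ethyl (2E,4S,5E)-4-hydroxy-7-[(4-methoxybenzyl)oxy]-5-[(1S,2E,6E)-3,7,11-trimethyl-1-(triethylsilyloxy)dodeca-2,6,10-trien-1-yl]hepta-2,5-dienoate
Product: 13 ethyl (2E,4S,5E)-7-[(4-methoxybenzyl)oxy]-4-(triethylsilyloxy)-5-[(1S,2E,6E)-3,7,11-trimethyl-1-(triethylsilyloxy)dodeca-2,6,10-trien-1-yl]hepta-2,5-dienoate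
Conditions: Et3SiOTf, 2,6-lutidine, CH2Cl2, −78 °C
Reagents that add atoms: triethylsilyl trifluoromethanesulfonate, CC[Si](CC)(CC)OS(=O)(=O)C(F)(F)F
Why: A silyl triflate with a hindered base silylates the crowded, doubly allylic C4 alcohol at low temperature without ionising it.

Step 9
Reactants: 13 ethyl (2E,4S,5E)-7-[(4-methoxybenzyl)oxy]-4-(triethylsilyloxy)-5-[(1S,2E,6E)-3,7,11-trimethyl-1-(triethylsilyloxy)dodeca-2,6,10-trien-1-yl]hepta-2,5-dienoate
Product: 14 ethyl (2E,4S,5E)-7-hydroxy-4-(triethylsilyloxy)-5-[(1S,2E,6E)-3,7,11-trimethyl-1-(triethylsilyloxy)dodeca-2,6,10-trien-1-yl]hepta-2,5-dienoate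
Conditions: DDQ, CH2Cl2/pH 7 phosphate buffer, 0 °C
Reagents that add atoms: none
Why: Oxidative cleavage of the 4-methoxybenzyl ether by DDQ in buffered wet dichloromethane; silyl ethers, the enoate and the isolated trisubstituted alkenes are inert, and the primary allylic alcohol needed for the epoxidation is released.

Step 10
Reactants: 14 ethyl (2E,4S,5E)-7-hydroxy-4-(triethylsilyloxy)-5-[(1S,2E,6E)-3,7,11-trimethyl-1-(triethylsilyloxy)dodeca-2,6,10-trien-1-yl]hepta-2,5-dienoate
Product: 15 ethyl (2E,4S)-4-{(2S,3S)-3-(hydroxymethyl)-2-[(1S,2E,6E)-3,7,11-trimethyl-1-(triethylsilyloxy)dodeca-2,6,10-trien-1-yl]oxiran-2-yl}-4-(triethylsilyloxy)but-2-enoate (oxirane carbons configured as C5 and C6 of 21)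
Conditions: Ti(OiPr)4 (1.0 equiv), L-(+)-diethyl tartrate (1.2 equiv), t-BuOOH, 4 Å molecular sieves, CH2Cl2, −20 °C
Reagents that add atoms: tert-butyl hydroperoxide, CC(C)(C)OO
Why: Sharpless asymmetric epoxidation: the titanium tartrate binds the only free hydroxyl (C1) and epoxidises C5=C6 alone; L-(+)-tartrate attacks the face that turns (E)-alk-2-en-1-ols into (2S,3S)-epoxy alcohols, which here gives the C5/C6 configuration of 21, and the cis relation of C4 and C1 on the oxirane follows from the alkene geometry.

Step 11
Reactants: 15 ethyl (2E,4S)-4-{(2S,3S)-3-(hydroxymethyl)-2-[(1S,2E,6E)-3,7,11-trimethyl-1-(triethylsilyloxy)dodeca-2,6,10-trien-1-yl]oxiran-2-yl}-4-(triethylsilyloxy)but-2-enoate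
Product: 16 ethyl (2E,4S)-4-{(2S,3R)-3-formyl-2-[(1S,2E,6E)-3,7,11-trimethyl-1-(triethylsilyloxy)dodeca-2,6,10-trien-1-yl]oxiran-2-yl}-4-(triethylsilyloxy)but-2-enoate (same spatial arrangement as 15)
Conditions: Dess–Martin periodinane, NaHCO3, CH2Cl2, 0 °C to rt
Reagents that add atoms: none
Why: Dess–Martin oxidation of a 2,3-epoxy alcohol gives the epoxy aldehyde under buffered conditions that do not epimerise C6; the product is used directly.

Step 12
Reactants: 16 ethyl (2E,4S)-4-{(2S,3R)-3-formyl-2-[(1S,2E,6E)-3,7,11-trimethyl-1-(triethylsilyloxy)dodeca-2,6,10-trien-1-yl]oxiran-2-yl}-4-(triethylsilyloxy)but-2-enoate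
Product: 17 ethyl (1R,4S,5R,6S)-1-hydroxy-4-(triethylsilyloxy)-5-[(1S,2E,6E)-3,7,11-trimethyl-1-(triethylsilyloxy)dodeca-2,6,10-trien-1-yl]-5,6-epoxycyclohex-2-ene-2-carboxylate (target numbering; oxirane oxygen trans to the C4 silyloxy group and to the C1 hydroxyl)
Conditions: PMe3 (1.0 equiv), tert-amyl alcohol/THF 1:1 (0.02 M), −20 °C to rt
Reagents that add atoms: none
Why: Trimethylphosphine adds reversibly to C3 of the enoate to give a β-phosphonium ester enolate whose C2 attacks the C1 aldehyde; proton transfer from C2 to the new alkoxide, helped by the alcohol co-solvent, and E1cB loss of the phosphine restore the C2=C3 alkene, now inside the ring. The closest known reaction type is the phosphine-mediated intramolecular Morita–Baylis–Hillman cyclisation of enoate aldehydes. The six-membered ring C1–C6 closes in the 6-exo-trig mode on the aldehyde carbonyl with the enolate double bond outside the ring, which is possible because C4 and C1 are cis on the oxirane. The one new stereocentre, C1, is governed by the adjacent oxirane (closure through the aldehyde conformer with C=O anti to the C6–O bond should put the hydroxyl trans to the oxirane oxygen), but it is erased in step 15, so either epimer serves. The step needs chemoselectivity: the soft phosphine must choose the Michael acceptor over the trisubstituted oxirane, which low temperature secures, and the C4 silyloxy group must not be expelled from the phosphonium intermediate, which its poor leaving-group ability secures. Intermolecular Rauhut–Currier or aldol coupling is held back by dilution, and C4, C5, C6 and C1' are not acidic under these conditions.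

Step 13
Reactants: 17 ethyl (1R,4S,5R,6S)-1-hydroxy-4-(triethylsilyloxy)-5-[(1S,2E,6E)-3,7,11-trimethyl-1-(triethylsilyloxy)dodeca-2,6,10-trien-1-yl]-5,6-epoxycyclohex-2-ene-2-carboxylate
Product: 18 (1R,4S,5R,6S)-2-(hydroxymethyl)-4-(triethylsilyloxy)-5-[(1S,2E,6E)-3,7,11-trimethyl-1-(triethylsilyloxy)dodeca-2,6,10-trien-1-yl]-5,6-epoxycyclohex-2-en-1-ol
Conditions: i-Bu2AlH (4 equiv), CH2Cl2, −78 °C; aq. potassium sodium tartrate
Reagents that add atoms: none
Why: 1,2-Reduction of the α,β-unsaturated ester by i-Bu2AlH at −78 °C gives the allylic alcohol; at this temperature the oxirane and the silyl ethers are not attacked.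

Step 14
Reactants: 18 (1R,4S,5R,6S)-2-(hydroxymethyl)-4-(triethylsilyloxy)-5-[(1S,2E,6E)-3,7,11-trimethyl-1-(triethylsilyloxy)dodeca-2,6,10-trien-1-yl]-5,6-epoxycyclohex-2-en-1-ol
Product: 19 [(1R,4S,5R,6S)-1-hydroxy-4-(triethylsilyloxy)-5-[(1S,2E,6E)-3,7,11-trimethyl-1-(triethylsilyloxy)dodeca-2,6,10-trien-1-yl]-5,6-epoxycyclohex-2-en-2-yl]methyl acetate
Conditions: AcCl (1.1 equiv), 2,4,6-collidine, CH2Cl2, −78 °C
Reagents that add atoms: acetyl chloride, CC(Cl)=O
Why: Acetyl chloride with collidine at −78 °C acylates primary hydroxyls selectively over secondary ones, and the C1 hydroxyl is secondary and flanked by the oxirane and the ring alkene.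

Step 15
Reactants: 19 [(1R,4S,5R,6S)-1-hydroxy-4-(triethylsilyloxy)-5-[(1S,2E,6E)-3,7,11-trimethyl-1-(triethylsilyloxy)dodeca-2,6,10-trien-1-yl]-5,6-epoxycyclohex-2-en-2-yl]methyl acetate
Product: 20 [(4S,5R,6R)-1-oxo-4-(triethylsilyloxy)-5-[(1S,2E,6E)-3,7,11-trimethyl-1-(triethylsilyloxy)dodeca-2,6,10-trien-1-yl]-5,6-epoxycyclohex-2-en-2-yl]methyl acetate
Conditions: Dess–Martin periodinane, NaHCO3, CH2Cl2, 0 °C
Reagents that add atoms: none
Why: Dess–Martin oxidation of the allylic, oxirane-flanked secondary alcohol gives the enone under bicarbonate buffering; both C1 epimers converge on 20, and no base is present that could eliminate the C4 silyloxy group or displace the allylic acetate.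

Step 16
Reactants: 20 [(4S,5R,6R)-1-oxo-4-(triethylsilyloxy)-5-[(1S,2E,6E)-3,7,11-trimethyl-1-(triethylsilyloxy)dodeca-2,6,10-trien-1-yl]-5,6-epoxycyclohex-2-en-2-yl]methyl acetate
Product: 21 [(4S,5R,6R)-4-hydroxy-5-[(1S,2E,6E)-1-hydroxy-3,7,11-trimethyldodeca-2,6,10-trien-1-yl]-1-oxo-5,6-epoxycyclohex-2-en-2-yl]methyl acetate (CNP0137670.2)
Conditions: HF·pyridine, pyridine, THF, 0 °C to rt
Reagents that add atoms: none
Why: Buffered HF·pyridine cleaves both triethylsilyl ethers under mildly acidic, weakly nucleophilic conditions that spare the epoxy enone, the allylic acetate and the allylic C1' alcohol; the four stereocentres are untouched.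

## Compound list

1 | (2E,6E)-farnesol | OC/C=C(\C)CC/C=C(\C)CCC=C(C)C | starting material
2 | (2E,6E)-farnesal | O=C/C=C(\C)CC/C=C(\C)CCC=C(C)C | intermediate
3 | 4-methoxybenzyl propargyl ether, 1-methoxy-4-[(prop-2-yn-1-yloxy)methyl]benzene | C#CCOCc1ccc(OC)cc1 | starting material
4 | (4S,5E,9E)-1-[(4-methoxybenzyl)oxy]-6,10,14-trimethylpentadeca-5,9,13-trien-2-yn-4-ol | COc1ccc(COCC#C[C@@H](O)/C=C(\C)CC/C=C(\C)CCC=C(C)C)cc1 | intermediate
5 | (2Z,4S,5E,9E)-1-[(4-methoxybenzyl)oxy]-6,10,14-trimethyl-3-(tributylstannyl)pentadeca-2,5,9,13-tetraen-4-ol (tin cis to the C1 methylene) | COc1ccc(COC/C=C(\[Sn](CCCC)(CCCC)CCCC)[C@@H](O)/C=C(\C)CC/C=C(\C)CCC=C(C)C)cc1 | intermediate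
6 | (2Z,4S,5E,9E)-3-iodo-1-[(4-methoxybenzyl)oxy]-6,10,14-trimethylpentadeca-2,5,9,13-tetraen-4-ol | COc1ccc(COC/C=C(\I)[C@@H](O)/C=C(\C)CC/C=C(\C)CCC=C(C)C)cc1 | intermediate
7 | triethylsilyl ether of 6 | COc1ccc(COC/C=C(\I)[C@@H](O[Si](CC)(CC)CC)/C=C(\C)CC/C=C(\C)CCC=C(C)C)cc1 | intermediate
8 | alkenyllithium from 7 (lithium in place of iodine at C5, cis to the C1 methylene) | COc1ccc(COC/C=C(\[Li])[C@@H](O[Si](CC)(CC)CC)/C=C(\C)CC/C=C(\C)CCC=C(C)C)cc1 | intermediate
9 | (2Z)-4-[(4-methoxybenzyl)oxy]-2-[(1S,2E,6E)-3,7,11-trimethyl-1-(triethylsilyloxy)dodeca-2,6,10-trien-1-yl]but-2-enal | COc1ccc(COC/C=C(\C=O)[C@@H](O[Si](CC)(CC)CC)/C=C(\C)CC/C=C(\C)CCC=C(C)C)cc1 | intermediate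
10 | ethyl propiolate | C#CC(=O)OCC | starting material
11 | ethyl (4S,5E)-4-hydroxy-7-[(4-methoxybenzyl)oxy]-5-[(1S,2E,6E)-3,7,11-trimethyl-1-(triethylsilyloxy)dodeca-2,6,10-trien-1-yl]hept-5-en-2-ynoate | CCOC(=O)C#C[C@H](O)/C(=C\COCc1ccc(OC)cc1)[C@@H](O[Si](CC)(CC)CC)/C=C(\C)CC/C=C(\C)CCC=C(C)C | intermediate
12 | ethyl (2E,4S,5E)-4-hydroxy-7-[(4-methoxybenzyl)oxy]-5-[(1S,2E,6E)-3,7,11-trimethyl-1-(triethylsilyloxy)dodeca-2,6,10-trien-1-yl]hepta-2,5-dienoate | CCOC(=O)/C=C/[C@H](O)/C(=C\COCc1ccc(OC)cc1)[C@@H](O[Si](CC)(CC)CC)/C=C(\C)CC/C=C(\C)CCC=C(C)C | intermediate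
13 | C4 triethylsilyl ether of 12 | CCOC(=O)/C=C/[C@H](O[Si](CC)(CC)CC)/C(=C\COCc1ccc(OC)cc1)[C@@H](O[Si](CC)(CC)CC)/C=C(\C)CC/C=C(\C)CCC=C(C)C | intermediate
14 | ethyl (2E,4S,5E)-7-hydroxy-4-(triethylsilyloxy)-5-[(1S,2E,6E)-3,7,11-trimethyl-1-(triethylsilyloxy)dodeca-2,6,10-trien-1-yl]hepta-2,5-dienoate | CCOC(=O)/C=C/[C@H](O[Si](CC)(CC)CC)/C(=C\CO)[C@@H](O[Si](CC)(CC)CC)/C=C(\C)CC/C=C(\C)CCC=C(C)C | intermediate
15 | ethyl (2E,4S)-4-{(2S,3S)-3-(hydroxymethyl)-2-[(1S,2E,6E)-3,7,11-trimethyl-1-(triethylsilyloxy)dodeca-2,6,10-trien-1-yl]oxiran-2-yl}-4-(triethylsilyloxy)but-2-enoate | CCOC(=O)/C=C/[C@H](O[Si](CC)(CC)CC)[C@@]1([C@@H](O[Si](CC)(CC)CC)/C=C(\C)CC/C=C(\C)CCC=C(C)C)O[C@H]1CO | intermediate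
16 | ethyl (2E,4S)-4-{(2S,3R)-3-formyl-2-[(1S,2E,6E)-3,7,11-trimethyl-1-(triethylsilyloxy)dodeca-2,6,10-trien-1-yl]oxiran-2-yl}-4-(triethylsilyloxy)but-2-enoate | CCOC(=O)/C=C/[C@H](O[Si](CC)(CC)CC)[C@@]1([C@@H](O[Si](CC)(CC)CC)/C=C(\C)CC/C=C(\C)CCC=C(C)C)O[C@H]1C=O | intermediate
17 | ethyl (1R,4S,5R,6S)-1-hydroxy-4-(triethylsilyloxy)-5-[(1S,2E,6E)-3,7,11-trimethyl-1-(triethylsilyloxy)dodeca-2,6,10-trien-1-yl]-5,6-epoxycyclohex-2-ene-2-carboxylate | CCOC(=O)C1=C[C@H](O[Si](CC)(CC)CC)[C@@]2([C@@H](O[Si](CC)(CC)CC)/C=C(\C)CC/C=C(\C)CCC=C(C)C)O[C@H]2[C@@H]1O | intermediate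
18 | (1R,4S,5R,6S)-2-(hydroxymethyl)-4-(triethylsilyloxy)-5-[(1S,2E,6E)-3,7,11-trimethyl-1-(triethylsilyloxy)dodeca-2,6,10-trien-1-yl]-5,6-epoxycyclohex-2-en-1-ol | OCC1=C[C@H](O[Si](CC)(CC)CC)[C@@]2([C@@H](O[Si](CC)(CC)CC)/C=C(\C)CC/C=C(\C)CCC=C(C)C)O[C@H]2[C@@H]1O | intermediate
19 | [(1R,4S,5R,6S)-1-hydroxy-4-(triethylsilyloxy)-5-[(1S,2E,6E)-3,7,11-trimethyl-1-(triethylsilyloxy)dodeca-2,6,10-trien-1-yl]-5,6-epoxycyclohex-2-en-2-yl]methyl acetate | CC(=O)OCC1=C[C@H](O[Si](CC)(CC)CC)[C@@]2([C@@H](O[Si](CC)(CC)CC)/C=C(\C)CC/C=C(\C)CCC=C(C)C)O[C@H]2[C@@H]1O | intermediate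
20 | [(4S,5R,6R)-1-oxo-4-(triethylsilyloxy)-5-[(1S,2E,6E)-3,7,11-trimethyl-1-(triethylsilyloxy)dodeca-2,6,10-trien-1-yl]-5,6-epoxycyclohex-2-en-2-yl]methyl acetate | CC(=O)OCC1=C[C@H](O[Si](CC)(CC)CC)[C@@]2([C@@H](O[Si](CC)(CC)CC)/C=C(\C)CC/C=C(\C)CCC=C(C)C)O[C@H]2C1=O | intermediate
21 | [(4S,5R,6R)-4-hydroxy-5-[(1S,2E,6E)-1-hydroxy-3,7,11-trimethyldodeca-2,6,10-trien-1-yl]-1-oxo-5,6-epoxycyclohex-2-en-2-yl]methyl acetate (CNP0137670.2) | CC(=O)OCC1=C[C@H](O)[C@@]2([C@@H](O)/C=C(\C)CC/C=C(\C)CCC=C(C)C)O[C@H]2C1=O | target

## Step count and least certain steps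

Total step count: 16. Longest linear sequence: 16 steps from farnesol 1; compounds 3 and 10 are bought.

**Step 12 (key step).** The phosphine may fail to turn over, because enoates are weak acceptors and C3 is hindered by the adjacent silyloxy-bearing C4. It may also open or deoxygenate the activated oxirane. The phosphonium intermediate may lose the C4 silyloxy group by β-elimination, and the transient C1 alkoxide may trigger oxirane migration.

Fallback, from 16 back to 17: the same C1–C2 bond is made by a stoichiometric heteroatom-triggered Michael–aldol sequence. Me2AlSePh adds selenolate to C3 of 16 at −78 °C and the aluminium enolate closes onto the C1 aldehyde, giving the β-phenylselanyl hydroxy ester F1. Oxidation with H2O2 and pyridine at 0 °C, followed by syn-elimination of the selenoxide towards C2 (elimination towards the oxygen-bearing C4 is disfavoured), returns 17.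

**Step 10.** Facial selectivity may be poor and the reaction slow. The alkene carries branched, oxygenated substituents at both positions of C5, and the resident C4 and C1' centres exert their own bias, which cannot be predicted with confidence to agree with the tartrate.

Fallback, from 12 back to 15: the epoxidation is directed by the free C4 hydroxyl of 12 with Ti(OiPr)4 and t-BuOOH without tartrate. 1,3-Allylic strain between the C4 substituents and the cis C1 methylene holds the C4 hydrogen in the alkene plane, so the bound peroxide is delivered syn to the hydroxyl. This gives the threo epoxy alcohol F2, whose oxirane has the required configuration. Silylation with Et3SiOTf and 2,6-lutidine gives the bis(triethylsilyl) ether F3, and DDQ cleavage of the 4-methoxybenzyl ether returns 15.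

**Step 6.** Catalyst control may erode on the hindered α-branched enal next to the C1' centre (a mismatched pairing), and the enal may isomerise at C5=C6 under the Lewis-acidic zinc conditions.

Fallback, from 7 back to 12: the C4–C5 bond is formed instead. Iodide 7 is coupled with commercial ethyl (E)-4-oxobut-2-enoate using CrCl2 and catalytic NiCl2 in DMSO, a Nozaki–Hiyama–Kishi addition that keeps the alkene geometry and leaves the enoate alone. It gives 12 together with its C4 epimer, ethyl (2E,4R,5E)-4-hydroxy-7-[(4-methoxybenzyl)oxy]-5-[(1S,2E,6E)-3,7,11-trimethyl-1-(triethylsilyloxy)dodeca-2,6,10-trien-1-yl]hepta-2,5-dienoate F4, which is removed by chromatography. This path also bypasses steps 5 and 7.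

**Step 5.** The alkenyllithium may be lost by β-elimination of the C1' silyloxide or by silyl migration from oxygen to carbon, and the enal may partly isomerise during work-up.

Fallback, from 7 back to 9: palladium-catalysed formylation of 7 with Pd(PPh3)4 (zerovalent palladium), CO and slowly added Bu3SnH in THF at 50 °C gives 9 without any organolithium. No new compound is made.

Further compounds

F1 | step 12 | ethyl (4R,5R,6S)-1-hydroxy-3-(phenylselanyl)-4-(triethylsilyloxy)-5-[(1S,2E,6E)-3,7,11-trimethyl-1-(triethylsilyloxy)dodeca-2,6,10-trien-1-yl]-5,6-epoxycyclohexane-2-carboxylate (target numbering; mixture at C1, C2 and C3) | CCOC(=O)C1C([Se]c2ccccc2)[C@H](O[Si](CC)(CC)CC)[C@@]3([C@@H](O[Si](CC)(CC)CC)/C=C(\C)CC/C=C(\C)CCC=C(C)C)O[C@H]3C1O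
F2 | step 10 | ethyl (2E,4S)-4-hydroxy-4-{3-{[(4-methoxybenzyl)oxy]methyl}-2-[(1S,2E,6E)-3,7,11-trimethyl-1-(triethylsilyloxy)dodeca-2,6,10-trien-1-yl]oxiran-2-yl}but-2-enoate (oxirane carbons configured as C5 and C6 of 21) | CCOC(=O)/C=C/[C@H](O)[C@@]1([C@@H](O[Si](CC)(CC)CC)/C=C(\C)CC/C=C(\C)CCC=C(C)C)O[C@H]1COCc2ccc(OC)cc2
F3 | step 10 | C4 triethylsilyl ether of F2 | CCOC(=O)/C=C/[C@H](O[Si](CC)(CC)CC)[C@@]1([C@@H](O[Si](CC)(CC)CC)/C=C(\C)CC/C=C(\C)CCC=C(C)C)O[C@H]1COCc2ccc(OC)cc2
F4 | step 6 | ethyl (2E,4R,5E)-4-hydroxy-7-[(4-methoxybenzyl)oxy]-5-[(1S,2E,6E)-3,7,11-trimethyl-1-(triethylsilyloxy)dodeca-2,6,10-trien-1-yl]hepta-2,5-dienoate | CCOC(=O)/C=C/[C@@H](O)/C(=C\COCc1ccc(OC)cc1)[C@@H](O[Si](CC)(CC)CC)/C=C(\C)CC/C=C(\C)CCC=C(C)C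
F0 | step 5 | none | none
A1 | alternative 1 | cis-fused dihydroxy lactone with C4 tert-butyldimethylsilyl ether and ring methyl ester | COC(=O)C1=C[C@H](O[Si](C)(C)C(C)(C)C)[C@]2(O)[C@@H](O)C(=O)O[C@@H]2C1
A2 | alternative 1 | fused butenolide with C5=C1' alkene, C4 tert-butyldimethylsilyl ether and ring methyl ester | COC(=O)C1=C[C@H](O[Si](C)(C)C(C)(C)C)C2=CC(=O)O[C@@H]2C1
A3 | alternative 2 | 4-hydroxycyclohex-2-enone 5,6-cyclic carbonate with C7 acetate and silylated side chain | CC(=O)OCC1=C[C@H](O)[C@@]2([C@@H](O[Si](C)(C)C(C)(C)C)/C=C(\C)CC/C=C(\C)CCC=C(C)C)OC(=O)O[C@H]2C1=O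
A4 | alternative 2 | [2-(tert-butyldimethylsilyloxy)furan-3-yl]methyl acetate | CC(=O)OCc1ccoc1O[Si](C)(C)C(C)(C)C
A5 | alternative 2 | 4-[(1S,2E,6E)-1-(tert-butyldimethylsilyloxy)-3,7,11-trimethyldodeca-2,6,10-trien-1-yl]-1,3-dioxol-2-one | O=C1OC=C(O1)[C@@H](O[Si](C)(C)C(C)(C)C)/C=C(\C)CC/C=C(\C)CCC=C(C)C
A6 | alternative 3 | epoxycyclohexenol with free C4 hydroxyl, C1 4-methoxybenzyl ether, C7 acetate and C1' triethylsilyl ether | CC(=O)OCC1=C[C@H](O)[C@@]2([C@@H](O[Si](CC)(CC)CC)/C=C(\C)CC/C=C(\C)CCC=C(C)C)O[C@H]2[C@@H]1OCc3ccc(OC)cc3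
A7 | alternative 3 | open-chain Z-alkenyl iodide with the C4 aldehyde on the oxirane carbon C5 | CC(=O)OC/C(=C/I)[C@@H](OCc1ccc(OC)cc1)[C@@H]2O[C@@]2(C=O)[C@@H](O[Si](CC)(CC)CC)/C=C(\C)CC/C=C(\C)CCC=C(C)C
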